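**Strategy.** The N-methylpiperidine (N1', C2'–C6') is closed last at C6', the end remote from the benzylic C2' that sits on C6 of ring A between two oxygenated carbons (C5, C7) and is prone to ionisation. A rhodium-catalysed hydroaminomethylation of a terminal alkene brings in carbon monoxide as C6', forming C5'–C6' and N1'–C6' in one neutral operation that leaves C2' untouched. The precursor is an (R)-configured N-methyl homoallylic amine on a phloroglucinol ring bearing two MOM ethers and a para benzyl ether, made by sulfinimine allylation. After ring closure, ortho-lithiation, acylation, debenzylation, chalcone formation and catalytic asymmetric oxa-Michael closure build the (2S)-flavanone.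

Key step: step 7

Remark: primed locants (N1', C2' to C6') denote the piperidine, unprimed locants the chromanone, and ring B the 4-hydroxyphenyl group; the facial sense quoted for step 4 rests on the usual transition-state models, that for step 12 on the choice of catalyst pseudoenantiomer, and both would be confirmed on the first batch.

**Step 1**
Reactants: 1 2,4,6-trihydroxybenzaldehyde; 2 benzyl bromide
Product: 3 4-(benzyloxy)-2,6-dihydroxybenzaldehyde
Conditions: NaHCO3 (1.1 equiv), DMF, 25–40 °C
Reagents that add atoms: none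
Why: Williamson etherification in which one equivalent of a weak base ionises only the 4-OH, the most acidic hydroxyl (para to the formyl group and not hydrogen-bonded to it), so benzylation should occur there.

**Step 2**
Reactants: 3 4-(benzyloxy)-2,6-dihydroxybenzaldehyde
Product: 4 4-(benzyloxy)-2,6-bis(methoxymethoxy)benzaldehyde
Conditions: NaH (2.4 equiv), MOMCl (2.6 equiv), DMF, 0 °C → rt
Reagents that add atoms: chloromethyl methyl ether, COCCl
Why: O-alkylation of the bis-phenoxide with the reactive α-chloro ether (MOM protection) should cap both ortho hydroxyls, and the MOM groups later serve as metalation directors.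

**Step 3**
Reactants: 4 4-(benzyloxy)-2,6-bis(methoxymethoxy)benzaldehyde; 5 (S)-2-methylpropane-2-sulfinamide
Product: 6 (S)-N-[(E)-[4-(benzyloxy)-2,6-bis(methoxymethoxy)phenyl]methylidene]-2-methylpropane-2-sulfinamide
Conditions: Ti(OEt)4 (2 equiv), THF, 60 °C
Reagents that add atoms: none
Why: Ellman condensation, in which Ti(OEt)4 acts as Lewis acid and water scavenger, should give the E-configured N-sulfinyl aldimine from the hindered aldehyde with the sulfur configuration unchanged.

**Step 4**
Reactants: 6 (S)-N-[(E)-[4-(benzyloxy)-2,6-bis(methoxymethoxy)phenyl]methylidene]-2-methylpropane-2-sulfinamide; 7 allylmagnesium bromide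
Product: 8 (S)-N-[(1R)-1-[4-(benzyloxy)-2,6-bis(methoxymethoxy)phenyl]but-3-en-1-yl]-2-methylpropane-2-sulfinamide
Conditions: allylMgBr (1 M in Et2O, 1.5 equiv), CH2Cl2, −78 °C; then H2O
Reagents that add atoms: none
Why: Grignard 1,2-addition to an N-tert-butanesulfinyl aldimine through a six-membered chair transition state with magnesium on the sulfinyl oxygen should deliver the allyl group to the Re face of the (S)-sulfinyl imine and set C2' as R, the minor diastereomer being removable by chromatography.

**Step 5**
Reactants: 8 (S)-N-[(1R)-1-[4-(benzyloxy)-2,6-bis(methoxymethoxy)phenyl]but-3-en-1-yl]-2-methylpropane-2-sulfinamide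
Product: 9 (S)-N-[(1R)-1-[4-(benzyloxy)-2,6-bis(methoxymethoxy)phenyl]but-3-en-1-yl]-N,2-dimethylpropane-2-sulfinamide
Conditions: NaH (1.5 equiv), MeI (2 equiv), DMF, 0 °C → rt
Reagents that add atoms: iodomethane, CI
Why: SN2 N-methylation of the sulfinamide anion, which touches neither the sulfur nor the C2' stereocentre.

**Step 6**
Reactants: 9 (S)-N-[(1R)-1-[4-(benzyloxy)-2,6-bis(methoxymethoxy)phenyl]but-3-en-1-yl]-N,2-dimethylpropane-2-sulfinamide
Product: 10 (1R)-1-[4-(benzyloxy)-2,6-bis(methoxymethoxy)phenyl]-N-methylbut-3-en-1-amine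
Conditions: HCl (4 M in dioxane, 2 equiv), MeOH, 0 °C, 30 min; then aq. NaOH
Reagents that add atoms: none
Why: Acid methanolysis of the S–N bond (standard sulfinyl removal) is fast at 0 °C with a small excess of HCl, conditions under which the aryl MOM ethers should persist, and it leaves the C2'–N bond and hence the R configuration intact.

**Step 7**
Reactants: 10 (1R)-1-[4-(benzyloxy)-2,6-bis(methoxymethoxy)phenyl]-N-methylbut-3-en-1-amine
Product: 14 (2R)-2-[4-(benzyloxy)-2,6-bis(methoxymethoxy)phenyl]-1-methylpiperidine, via amino aldehyde 11 (not isolated), via cyclic hemiaminal 12 (not isolated), via cyclic enamine 13 (not isolated)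
Conditions: Rh(acac)(CO)2 (2 mol %), BIPHEPHOS (4 mol %), CO/H2 (1:3, 40 bar), THF, 80 °C
Reagents that add atoms: carbon monoxide, [C-]#[O+]
Why: Tandem hydroformylation–reductive amination (hydroaminomethylation): the rhodium hydride formed from Rh(acac)(CO)2 (monovalent rhodium) and BIPHEPHOS under syngas adds to the terminal alkene with rhodium on the terminal carbon, CO inserts and hydrogenolysis of the acyl releases linear aldehyde 11 (new bond C5'–C6'). The secondary amine then adds to the formyl carbon in a 6-exo-trig closure (new bond N1'–C6') to hemiaminal 12, which loses water to enamine 13 (C5'=C6'), and the same rhodium hydride hydrogenates this enamine to piperidine 14. The closest known reaction type is the rhodium–bisphosphite hydroaminomethylation of terminal alkenes with secondary amines, including its intramolecular form that converts alkenyl amines into cyclic amines. No stereocentre is created; C2', set in step 4, should keep its R configuration because none of its bonds is made or broken, the enamine double bond lies at C5'=C6' and the medium is neutral. The step needs linear rather than branched hydroformylation (the branched aldehyde would close to a methylpyrrolidine) and reduction of the enamine rather than of the aldehyde; the bulky wide-bite-angle bisphosphite acting on an unhindered terminal CH2 should secure the first, and fast intramolecular condensation under a hydrogen-rich gas mixture the second.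

**Step 8**
Reactants: 14 (2R)-2-[4-(benzyloxy)-2,6-bis(methoxymethoxy)phenyl]-1-methylpiperidine; 15 N-methoxy-N-methylacetamide
Product: 17 1-[6-(benzyloxy)-2,4-bis(methoxymethoxy)-3-[(2R)-1-methylpiperidin-2-yl]phenyl]ethan-1-one, via aryllithium 16 (not isolated)
Conditions: n-BuLi (1.3 equiv), THF, 0 °C, 1 h; then 15 (1.5 equiv), −78 °C → rt; then H2O
Reagents that add atoms: none
Why: Directed ortho-metalation removes one of the two equivalent ring hydrogens, each flanked by a coordinating MOM ether and the benzyl ether, and the aryllithium is acylated once by the Weinreb amide because the chelated tetrahedral adduct survives until the quench.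

**Step 9**
Reactants: 17 1-[6-(benzyloxy)-2,4-bis(methoxymethoxy)-3-[(2R)-1-methylpiperidin-2-yl]phenyl]ethan-1-one
Product: 18 1-[6-hydroxy-2,4-bis(methoxymethoxy)-3-[(2R)-1-methylpiperidin-2-yl]phenyl]ethan-1-one
Conditions: H2 (1 atm), 10% Pd/C, EtOAc, rt
Reagents that add atoms: none
Why: Hydrogenolysis of the aryl benzyl ether on palladium is fast at 1 atm, whereas the hindered ring C2'–N bond of the tertiary amine and the doubly ortho-substituted aryl ketone should react far more slowly, so the phenol para to the piperidine is freed selectively.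

**Step 10**
Reactants: 19 4-hydroxybenzaldehyde
Product: 20 4-(methoxymethoxy)benzaldehyde
Conditions: MOMCl (1.3 equiv), K2CO3 (2 equiv), acetone, rt
Reagents that add atoms: chloromethyl methyl ether, COCCl
Why: O-alkylation of the phenoxide (MOM protection) masks the phenol that would otherwise deactivate the aldehyde in the base-mediated aldol step.

**Step 11**
Reactants: 18 1-[6-hydroxy-2,4-bis(methoxymethoxy)-3-[(2R)-1-methylpiperidin-2-yl]phenyl]ethan-1-one; 20 4-(methoxymethoxy)benzaldehyde
Product: 21 (2E)-1-[6-hydroxy-2,4-bis(methoxymethoxy)-3-[(2R)-1-methylpiperidin-2-yl]phenyl]-3-[4-(methoxymethoxy)phenyl]prop-2-en-1-one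
Conditions: KOH (50% aq., excess), EtOH, rt; then cold 1 M HCl to pH 7
Reagents that add atoms: none
Why: Claisen–Schmidt condensation of the methyl ketone enolate with the non-enolisable aldehyde followed by E1cB dehydration should give the E-chalcone, which stays open as its phenoxide in the strongly basic medium.

**Step 12**
Reactants: 21 (2E)-1-[6-hydroxy-2,4-bis(methoxymethoxy)-3-[(2R)-1-methylpiperidin-2-yl]phenyl]-3-[4-(methoxymethoxy)phenyl]prop-2-en-1-one
Product: 22 (2S)-5,7-bis(methoxymethoxy)-2-[4-(methoxymethoxy)phenyl]-6-[(2R)-1-methylpiperidin-2-yl]-2,3-dihydro-4H-chromen-4-one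
Conditions: 9-amino(9-deoxy)epiquinine-derived or 9-amino(9-deoxy)epiquinidine-derived N'-[3,5-bis(trifluoromethyl)phenyl]thiourea (20 mol %; pseudoenantiomer chosen for the required 2S configuration), toluene, 0 °C → rt
Reagents that add atoms: none
Why: Bifunctional amine–thiourea catalysed intramolecular oxa-Michael addition (6-endo-trig) of a 2'-hydroxychalcone, in which the quinuclidine activates the phenol para to C6 while the thiourea binds the enone, so that the catalyst and not the remote C2' centre should direct the oxygen to the Si face of the β-carbon and set C2 as S; the C2 epimer is a diastereomer and can be removed, and both pseudoenantiomers of the catalyst are at hand for a pilot run to show the sense.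

**Step 13**
Reactants: 22 (2S)-5,7-bis(methoxymethoxy)-2-[4-(methoxymethoxy)phenyl]-6-[(2R)-1-methylpiperidin-2-yl]-2,3-dihydro-4H-chromen-4-one
Product: 23 (2S)-5,7-dihydroxy-2-(4-hydroxyphenyl)-6-[(2R)-1-methylpiperidin-2-yl]-2,3-dihydro-4H-chromen-4-one
Conditions: 3 M aq. HCl/MeOH (1:4), 40 °C; then aq. NaHCO3
Reagents that add atoms: none
Why: Acid-catalysed acetal cleavage removes the three MOM groups as dimethoxymethane, and at this temperature ring A, deactivated by the C4 carbonyl, should support neither ionisation of the C2'–N bond nor opening of the C2–O1 bond, so both stereocentres should be kept.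

**Compound list**

1 | 2,4,6-trihydroxybenzaldehyde | O=Cc1c(O)cc(O)cc1O | starting material
2 | benzyl bromide | BrCc1ccccc1 | starting material
3 | 4-(benzyloxy)-2,6-dihydroxybenzaldehyde | O=Cc1c(O)cc(OCc2ccccc2)cc1O | intermediate
4 | 4-(benzyloxy)-2,6-bis(methoxymethoxy)benzaldehyde | O=Cc1c(OCOC)cc(OCc2ccccc2)cc1OCOC | intermediate
5 | (S)-2-methylpropane-2-sulfinamide | CC(C)(C)[S@](=O)N | starting material
6 | (S)-N-[(E)-[4-(benzyloxy)-2,6-bis(methoxymethoxy)phenyl]methylidene]-2-methylpropane-2-sulfinamide | CC(C)(C)[S@](=O)/N=C/c1c(OCOC)cc(OCc2ccccc2)cc1OCOC | intermediate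
7 | allylmagnesium bromide | C=CC[Mg]Br | starting material
8 | (S)-N-[(1R)-1-[4-(benzyloxy)-2,6-bis(methoxymethoxy)phenyl]but-3-en-1-yl]-2-methylpropane-2-sulfinamide | CC(C)(C)[S@](=O)N[C@H](CC=C)c1c(OCOC)cc(OCc2ccccc2)cc1OCOC | intermediate
9 | (S)-N-[(1R)-1-[4-(benzyloxy)-2,6-bis(methoxymethoxy)phenyl]but-3-en-1-yl]-N,2-dimethylpropane-2-sulfinamide | CC(C)(C)[S@](=O)N(C)[C@H](CC=C)c1c(OCOC)cc(OCc2ccccc2)cc1OCOC | intermediate
10 | (1R)-1-[4-(benzyloxy)-2,6-bis(methoxymethoxy)phenyl]-N-methylbut-3-en-1-amine | CN[C@H](CC=C)c1c(OCOC)cc(OCc2ccccc2)cc1OCOC | intermediate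
11 | (5R)-5-[4-(benzyloxy)-2,6-bis(methoxymethoxy)phenyl]-5-(methylamino)pentanal (amino aldehyde, not isolated) | CN[C@H](CCCC=O)c1c(OCOC)cc(OCc2ccccc2)cc1OCOC | intermediate
12 | (6R)-6-[4-(benzyloxy)-2,6-bis(methoxymethoxy)phenyl]-1-methylpiperidin-2-ol, either configuration at the carbinol carbon (cyclic hemiaminal, not isolated) | CN1C(O)CCC[C@@H]1c1c(OCOC)cc(OCc2ccccc2)cc1OCOC | intermediate
13 | (2R)-2-[4-(benzyloxy)-2,6-bis(methoxymethoxy)phenyl]-1-methyl-1,2,3,4-tetrahydropyridine (cyclic enamine, not isolated) | CN1C=CCC[C@@H]1c1c(OCOC)cc(OCc2ccccc2)cc1OCOC | intermediate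
14 | (2R)-2-[4-(benzyloxy)-2,6-bis(methoxymethoxy)phenyl]-1-methylpiperidine | CN1CCCC[C@@H]1c1c(OCOC)cc(OCc2ccccc2)cc1OCOC | intermediate
15 | N-methoxy-N-methylacetamide | CC(=O)N(C)OC | starting material
16 | {6-(benzyloxy)-2,4-bis(methoxymethoxy)-3-[(2R)-1-methylpiperidin-2-yl]phenyl}lithium (aryllithium, not isolated) | CN1CCCC[C@@H]1c1c(OCOC)cc(OCc2ccccc2)c([Li])c1OCOC | intermediate
17 | 1-[6-(benzyloxy)-2,4-bis(methoxymethoxy)-3-[(2R)-1-methylpiperidin-2-yl]phenyl]ethan-1-one | CN1CCCC[C@@H]1c1c(OCOC)cc(OCc2ccccc2)c(C(C)=O)c1OCOC | intermediate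
18 | 1-[6-hydroxy-2,4-bis(methoxymethoxy)-3-[(2R)-1-methylpiperidin-2-yl]phenyl]ethan-1-one | CN1CCCC[C@@H]1c1c(OCOC)cc(O)c(C(C)=O)c1OCOC | intermediate
19 | 4-hydroxybenzaldehyde | O=Cc1ccc(O)cc1 | starting material
20 | 4-(methoxymethoxy)benzaldehyde | COCOc1ccc(C=O)cc1 | intermediate
21 | (2E)-1-[6-hydroxy-2,4-bis(methoxymethoxy)-3-[(2R)-1-methylpiperidin-2-yl]phenyl]-3-[4-(methoxymethoxy)phenyl]prop-2-en-1-one | CN1CCCC[C@@H]1c1c(OCOC)cc(O)c(C(=O)/C=C/c2ccc(OCOC)cc2)c1OCOC | intermediate
22 | (2S)-5,7-bis(methoxymethoxy)-2-[4-(methoxymethoxy)phenyl]-6-[(2R)-1-methylpiperidin-2-yl]-2,3-dihydro-4H-chromen-4-one | CN1CCCC[C@@H]1c1c(OCOC)cc2c(c1OCOC)C(=O)C[C@@H](c1ccc(OCOC)cc1)O2 | intermediate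
23 | (2S)-5,7-dihydroxy-2-(4-hydroxyphenyl)-6-[(2R)-1-methylpiperidin-2-yl]-2,3-dihydro-4H-chromen-4-one | CN1CCCC[C@@H]1c1c(O)cc2c(c1O)C(=O)C[C@@H](c1ccc(O)cc1)O2 | target

**Step count.** Total: 13 steps. Longest linear sequence: 12 steps (steps 1–9 and 11–13); step 10 is a one-step branch.

**Steps most likely to fail**

1. Step 7. The amine and the alkene may chelate rhodium and slow the catalyst. The alkene may migrate towards the benzylic position. Branched insertion would lead to a five-membered ring, and the sequence may stall at the enamine. The fallback closes the same N1'–C6' bond by N-alkylation and sets out from 6. 4-Chlorobutylmagnesium bromide F1 (from 1-bromo-4-chlorobutane and Mg) is added in CH2Cl2 at −48 °C by the same chair model to give (S)-N-[(1R)-1-[4-(benzyloxy)-2,6-bis(methoxymethoxy)phenyl]-5-chloropentyl]-2-methylpropane-2-sulfinamide F2. KHMDS in THF closes the ring by 6-exo-tet displacement of chloride to (2R)-2-[4-(benzyloxy)-2,6-bis(methoxymethoxy)phenyl]-1-[(S)-2-methylpropane-2-sulfinyl]piperidine F3. HCl in MeOH at 0 °C gives (2R)-2-[4-(benzyloxy)-2,6-bis(methoxymethoxy)phenyl]piperidine F4. Reductive methylation with aqueous formaldehyde and NaBH(OAc)3 comes back to the route at 14.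

2. Step 12. Facial selectivity may be poor, because the catalyst has to outrun a non-selective closure promoted by the substrate's own tertiary amine, and reversible ring opening may erode the ratio. The fallback sets C2 by carbon–carbon bond formation on a chromone and sets out from 18. N,N-Dimethylformamide dimethyl acetal (toluene, 90 °C) gives (2E)-3-(dimethylamino)-1-[6-hydroxy-2,4-bis(methoxymethoxy)-3-[(2R)-1-methylpiperidin-2-yl]phenyl]prop-2-en-1-one F5. Warm acetic acid cyclises it with loss of dimethylamine to 5,7-bis(methoxymethoxy)-6-[(2R)-1-methylpiperidin-2-yl]-4H-chromen-4-one F6. Rhodium-catalysed asymmetric 1,4-addition of commercial [4-(methoxymethoxy)phenyl]boronic acid then comes back to the route at 22; it would use [Rh(OH)(cod)]2 (monovalent rhodium) and an electron-poor atropisomeric bisphosphine of the MeO-F12-BIPHEP type, in the antipode that gives 2S, in toluene/H2O at 40 °C.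

3. Step 8. The base may deprotonate the benzylic OCH2 group, which would lead to Wittig rearrangement, and the hindered aryllithium may take a proton from the enolisable Weinreb amide, which returns 14. The fallback fixes the metalation site by halogenation and uses a non-enolisable electrophile; it sets out from 14. N-Bromosuccinimide (1.0 equiv, MeCN, −20 °C) brominates the activated ring to (2R)-2-[4-(benzyloxy)-3-bromo-2,6-bis(methoxymethoxy)phenyl]-1-methylpiperidine F7. Bromine–lithium exchange with n-BuLi in THF at −78 °C regenerates 16, which is trapped with acetaldehyde to 1-[6-(benzyloxy)-2,4-bis(methoxymethoxy)-3-[(2R)-1-methylpiperidin-2-yl]phenyl]ethan-1-ol F8 as a mixture of carbinol epimers. Oxidation with Dess–Martin periodinane comes back to the route at 17.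

**Further compounds**

F1 | step 7 | 4-chlorobutylmagnesium bromide | ClCCCC[Mg]Br
F2 | step 7 | (S)-N-[(1R)-1-[4-(benzyloxy)-2,6-bis(methoxymethoxy)phenyl]-5-chloropentyl]-2-methylpropane-2-sulfinamide | CC(C)(C)[S@](=O)N[C@H](CCCCCl)c1c(OCOC)cc(OCc2ccccc2)cc1OCOC
F3 | step 7 | (2R)-2-[4-(benzyloxy)-2,6-bis(methoxymethoxy)phenyl]-1-[(S)-2-methylpropane-2-sulfinyl]piperidine | CC(C)(C)[S@](=O)N1CCCC[C@@H]1c1c(OCOC)cc(OCc2ccccc2)cc1OCOC
F4 | step 7 | (2R)-2-[4-(benzyloxy)-2,6-bis(methoxymethoxy)phenyl]piperidine | N1CCCC[C@@H]1c1c(OCOC)cc(OCc2ccccc2)cc1OCOC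
F5 | step 12 | (2E)-3-(dimethylamino)-1-[6-hydroxy-2,4-bis(methoxymethoxy)-3-[(2R)-1-methylpiperidin-2-yl]phenyl]prop-2-en-1-one | CN1CCCC[C@@H]1c1c(OCOC)cc(O)c(C(=O)/C=C/N(C)C)c1OCOC
F6 | step 12 | 5,7-bis(methoxymethoxy)-6-[(2R)-1-methylpiperidin-2-yl]-4H-chromen-4-one | CN1CCCC[C@@H]1c1c(OCOC)cc2occc(=O)c2c1OCOC
F7 | step 8 | (2R)-2-[4-(benzyloxy)-3-bromo-2,6-bis(methoxymethoxy)phenyl]-1-methylpiperidine | CN1CCCC[C@@H]1c1c(OCOC)cc(OCc2ccccc2)c(Br)c1OCOC
F8 | step 8 | 1-[6-(benzyloxy)-2,4-bis(methoxymethoxy)-3-[(2R)-1-methylpiperidin-2-yl]phenyl]ethan-1-ol (both carbinol epimers) | CN1CCCC[C@@H]1c1c(OCOC)cc(OCc2ccccc2)c(C(C)O)c1OCOC
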